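(Its constants are those of an exercise, and the outcome is calculated.)

The ratio of partner's two first-order losses, decay to decomposed reagent against conversion to second intermediate, is 1.50 to one, and I start from it.

| setting | Wednesday's | Friday's | Tuesday's | Saturday's |
|---|---|---|---|---|
| substrate | 0.10 M | 0.10 M (fed, over 1.25 h) | 0.10 M | 0.10 M |
| partner | 0.100 M | 0.100 M | 0.100 M | 0.100 M (fed, over 1.25 h) |
| remark | one stirred flow tank at steady state, fed with the mixture as stated, mean residence time 2.5 h | all but substrate at the start; substrate goes in evenly over 1.25 h, the run ends at 2.5 h | everything together in a closed stirred flask, run for 2.5 h | a stirred flask in which partner is dosed at a steady rate over 1.25 h without added volume, worked up at 2.5 h |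
| time |  | 2.5 h | 2.5 h | 2.5 h |

    substrate → open intermediate (k1 = 0.0024 s⁻¹)
    partner → second intermediate (k2 = 0.0018 s⁻¹)
    open intermediate + second intermediate ⇌ product (K3 = 11 L mol⁻¹, k3 = 0.018 L mol⁻¹ s⁻¹)
    partner → decomposed reagent (k4 = 0.0027 s⁻¹)

- the stated concentrations are those of everything mixed, before any reaction; amounts are the same in each set-up
- the feed brings no volume worth counting
- run time (Friday's): 2.5 h

1. the set-up with the highest amount of open intermediate at the outlet or at the end, in percent of the substrate put in ("none" if the first two lie within 2 percentage points) (Wednesday's / Friday's / Tuesday's / Saturday's / none)
2. amount of open intermediate at the outlet or at the end, in percent of the substrate put in, Wednesday's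
3. amount of open intermediate at the outlet or at the end, in percent of the substrate put in, Friday's
4. amount of open intermediate at the outlet or at the end, in percent of the substrate put in, Tuesday's
5. amount of open intermediate at the outlet or at the end, in percent of the substrate put in, Saturday's

I carry the partner's share, the conversion constant of partner to second intermediate over the sum of its two loss constants: 40.0%. Both arrows are first order in partner, so the share holds at any [partner], dosed or not.

How much second intermediate can the batch flasks make? The share of 0.100 M gives 0.0400 M, less than the 0.10 M of substrate, so second intermediate is the limiting reagent of the association.

Do the conversions finish? Friday's and Saturday's have 1.25 h after the dose. That holds 15.6 half-lives of substrate and 29.2 of partner, so I take both as complete.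

What does the association then leave? If it balances, [product] = K([open intermediate])([second intermediate]) gives 0.0189 M of product, so 81.1% stays open intermediate.

Does it balance in time? Its relaxation constant is 0.00348 s⁻¹, a lifetime of 4.79 min, shorter than the tail. So the batch flasks end level, and I say best is none.

Wednesday's tank keeps 4.42% of its substrate and makes 0.0390 M of second intermediate. The outflow carries product away as well, so I add it to the backward step in the product balance. That gives 0.0174 M of product, less than the batch 0.0189 M, and 78.2% stays open intermediate.

The forecast also says none, with 81.1% for the batch flasks, since “the reversible step relaxes fast enough to reach the same equilibrium”, and 78.2% for Wednesday's.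

The simulation gives none: 78.2% for Wednesday's, 81.1% for Friday's, 81.1% for Tuesday's, 81.1% for Saturday's. In Friday's, partner peaked at 0.100 M and substrate at 0.00926 M while the dose ran. In Saturday's, partner peaked at 0.00494 M while it was dosed into the substrate. Saturday's product, 18.9% of the substrate charged, holds 47.2% of the second intermediate the share gives. With 0.131 M of partner in Saturday's, the share gives 0.0524 M, and the balance then moves the answer by 5 percentage points; the simulated move there is 5 points.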